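**Retrosynthetic overview**
1. Target 10 is cut at the O7–CH2 bond of the prenyl ether: 2'-hydroxygenistein 6 plus a prenyl donor made in the flask from prenol 7 and carbodiimide 8. This C–O bond is formed last.
2. 6 comes from its 2',4'-dimethyl ether 5 by O-demethylation.
3. 5 comes from deoxybenzoin 3 by closing ring C through the O1–C2 bond with one carbon from DMF; 3 comes from C-acylation of phloroglucinol 1 with arylacetic acid 2.
4. Rings A and B are bought; ring C (the pyranone) is the only ring formed, in step 1.

Assumption: the target has no stereocentre and no stereogenic double bond, so it is one achiral compound and no stereoselective step is needed.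

**Route**

Step 1
Reactants: 1 phloroglucinol (benzene-1,3,5-triol); 2 (2,4-dimethoxyphenyl)acetic acid
Product: 5 isoflavone dimethyl ether [3-(2,4-dimethoxyphenyl)-5,7-dihydroxy-4H-chromen-4-one], via deoxybenzoin 3 (not isolated), via enaminone 4 (not isolated)
Conditions: BF3·OEt2 (neat), 85 °C, 1.5 h; then DMF, MsCl, 70 °C, 2 h; H2O
Reagents that add atoms: N,N-dimethylformamide, CN(C)C=O
Why: BF3-promoted Friedel–Crafts C-acylation of the electron-rich triol gives 3 (held as its boron chelate, which stops a second acylation), the iminium reagent from DMF/MsCl aminomethylenates its CH2 to 4, and the ortho-OH adds to the enamine carbon with loss of dimethylamine to close ring C through O1–C2 (one-pot deoxybenzoin isoflavone synthesis); no stereocentre is formed.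

Step 2
Reactants: 5 isoflavone dimethyl ether [3-(2,4-dimethoxyphenyl)-5,7-dihydroxy-4H-chromen-4-one]
Product: 6 tetrahydroxyisoflavone 2'-hydroxygenistein [3-(2,4-dihydroxyphenyl)-5,7-dihydroxy-4H-chromen-4-one]
Conditions: BBr3 (7 equiv), CH2Cl2, −78 °C to 23 °C, 16 h; MeOH, H2O
Reagents that add atoms: none
Why: BBr3 binds each aryl methyl ether oxygen and bromide removes the methyl group by SN2 (Lewis-acid O-demethylation), while the chromone and its chelated 5-OH are stable to these conditions; no stereocentre is formed.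

Step 3
Reactants: 6 tetrahydroxyisoflavone 2'-hydroxygenistein; 7 prenol (3-methylbut-2-en-1-ol); 8 N,N'-diisopropylcarbodiimide
Product: 10 target CNP0425118.0 [3-(2,4-dihydroxyphenyl)-5-hydroxy-7-(3-methylbut-2-enyloxy)-4H-chromen-4-one], via O-prenylisourea 9 (not isolated)
Conditions: 7 (1.10 equiv), 8 (1.05 equiv), CuCl (2 mol %), neat, 23 °C, 16 h; then 6 (1.00 equiv), THF, 50 °C, 24 h
Reagents that add atoms: none
Why: Proposed new method: acidity-gated, base-free prenyl transfer to one hydroxyl of an unprotected polyphenol — in THF only the vinylogous-acid 7-OH (pKa about 7, against about 10 for 2'- and 4'-OH and about 13 for the chelated 5-OH) protonates the isourea nitrogen of 9, and the resulting isouronium/7-phenoxide contact ion pair collapses by SN2 at the primary allylic CH2 to give the linear ether and N,N'-diisopropylurea, with no free base to form di-anions and no stereocentre formed; the closest known reaction type is the esterification of carboxylic acids with O-alkylisoureas (a Mitsunobu-like alkylation of acidic pronucleophiles), which has not been used to select one phenol among several or to transfer a prenyl group in this way.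

**Compound list**
1 | phloroglucinol (benzene-1,3,5-triol) | Oc1cc(O)cc(O)c1 | starting material
2 | (2,4-dimethoxyphenyl)acetic acid | COc1ccc(CC(=O)O)c(OC)c1 | starting material
3 | deoxybenzoin, 2-(2,4-dimethoxyphenyl)-1-(2,4,6-trihydroxyphenyl)ethan-1-one | COc1ccc(CC(=O)c2c(O)cc(O)cc2O)c(OC)c1 | intermediate
4 | enaminone, 3-(dimethylamino)-2-(2,4-dimethoxyphenyl)-1-(2,4,6-trihydroxyphenyl)prop-2-en-1-one (double-bond geometry not defined; it is lost on ring closure) | CN(C)C=C(C(=O)c1c(O)cc(O)cc1O)c1ccc(OC)cc1OC | intermediate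
5 | isoflavone dimethyl ether, 3-(2,4-dimethoxyphenyl)-5,7-dihydroxy-4H-chromen-4-one | COc1ccc(-c2coc3cc(O)cc(O)c3c2=O)c(OC)c1 | intermediate
6 | 2'-hydroxygenistein, 3-(2,4-dihydroxyphenyl)-5,7-dihydroxy-4H-chromen-4-one | Oc1ccc(-c2coc3cc(O)cc(O)c3c2=O)c(O)c1 | intermediate
7 | prenol (3-methylbut-2-en-1-ol) | CC(C)=CCO | starting material
8 | N,N'-diisopropylcarbodiimide | CC(C)N=C=NC(C)C | starting material
9 | O-prenylisourea, 3-methylbut-2-enyl N,N'-diisopropylcarbamimidate | CC(C)=CCOC(=NC(C)C)NC(C)C | intermediate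
10 | CNP0425118.0, 3-(2,4-dihydroxyphenyl)-5-hydroxy-7-(3-methylbut-2-enyloxy)-4H-chromen-4-one (achiral) | CC(C)=CCOc1cc(O)c2c(=O)c(-c3ccc(O)cc3O)coc2c1 | target

**Step count**
Total steps: 3. Longest linear sequence: 3.

**Steps most likely to fail, with fallbacks**

Step 3 (the proposed new method). The ion pair may collapse through a prenyl cation, giving the tertiary ether or C-prenylation at C6/C8. The isourea may also be too sluggish at 50 °C, or leak to O4'. The fallback uses known chemistry and controls the site with protecting groups instead of acidity. It sets out from 6. Exhaustive acetylation (Ac2O, pyridine, DMAP cat., 60 °C) gives 5,7,2',4'-tetraacetoxyisoflavone F1. Thiophenol and imidazole in NMP at 0 °C remove only the most activated 7-O-acetyl group to give 5,2',4'-triacetoxy-7-hydroxyisoflavone F2. Mitsunobu etherification with prenol 7 (PPh3, DIAD, THF, 0 °C to 23 °C) gives 5,2',4'-triacetoxy-7-(3-methylbut-2-enyloxy)isoflavone F3. Methanolysis of the three acetates (K2CO3, MeOH, 23 °C, then AcOH) comes back to the route at 10.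

Step 2. The hindered 2'-OMe may cleave incompletely, or the freed 2'-OH may add to C2 under Lewis acid and divert material to a 3-aroylbenzofuran. The fallback avoids Lewis-acid ether cleavage by carrying benzyl ethers removed with hydrogen. It sets out from 1. Commercial 2,4-bis(benzyloxy)benzaldehyde is homologated by Van Leusen reductive cyanation (TosMIC, KOt-Bu, DME, −40 °C; then MeOH, reflux) to [2,4-bis(benzyloxy)phenyl]acetonitrile F4. Houben–Hoesch reaction of F4 with 1 (ZnCl2, HCl gas, Et2O, 0 °C) gives 2-[2,4-bis(benzyloxy)phenyl]-1-(2,4,6-trihydroxyphenyl)ethan-1-iminium chloride F5. Hot water (100 °C) hydrolyses it to 2-[2,4-bis(benzyloxy)phenyl]-1-(2,4,6-trihydroxyphenyl)ethan-1-one F6. Ring closure with HC(OEt)3, pyridine and catalytic piperidine at 120 °C gives 3-[2,4-bis(benzyloxy)phenyl]-5,7-dihydroxy-4H-chromen-4-one F7. Hydrogenolysis (H2 1 atm, 10% Pd/C, EtOAc/MeOH, 23 °C, stopped after two equivalents of H2 to spare the C2=C3 bond) comes back to the route at 6.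

Step 1. The one-pot acylation may give tars or a poor yield, and the telescoped cyclisation may stall on the crude boron complex. The fallback makes the ketone from a nitrile and isolates it before ring closure. It sets out from 1. Houben–Hoesch reaction with commercial (2,4-dimethoxyphenyl)acetonitrile (ZnCl2, HCl gas, Et2O, 0 °C) gives 2-(2,4-dimethoxyphenyl)-1-(2,4,6-trihydroxyphenyl)ethan-1-iminium chloride F8. Hydrolysis in water at 100 °C comes back to the route at 3, now isolated and purified. 3 is then cyclised to 5 in a separate flask with the DMF, BF3·OEt2, MsCl stage of step 1.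

**Further compounds**
F1 | step 3 | 5,7,2',4'-tetraacetoxyisoflavone | CC(=O)Oc1ccc(-c2coc3cc(OC(C)=O)cc(OC(C)=O)c3c2=O)c(OC(C)=O)c1
F2 | step 3 | 5,2',4'-triacetoxy-7-hydroxyisoflavone | CC(=O)Oc1ccc(-c2coc3cc(O)cc(OC(C)=O)c3c2=O)c(OC(C)=O)c1
F3 | step 3 | 5,2',4'-triacetoxy-7-(3-methylbut-2-enyloxy)isoflavone | CC(C)=CCOc1cc(OC(C)=O)c2c(=O)c(-c3ccc(OC(C)=O)cc3OC(C)=O)coc2c1
F4 | step 2 | [2,4-bis(benzyloxy)phenyl]acetonitrile | N#CCc1ccc(OCc2ccccc2)cc1OCc1ccccc1
F5 | step 2 | 2-[2,4-bis(benzyloxy)phenyl]-1-(2,4,6-trihydroxyphenyl)ethan-1-iminium chloride | [NH2+]=C(Cc1ccc(OCc2ccccc2)cc1OCc1ccccc1)c1c(O)cc(O)cc1O.[Cl-]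
F6 | step 2 | 2-[2,4-bis(benzyloxy)phenyl]-1-(2,4,6-trihydroxyphenyl)ethan-1-one | O=C(Cc1ccc(OCc2ccccc2)cc1OCc1ccccc1)c1c(O)cc(O)cc1O
F7 | step 2 | 3-[2,4-bis(benzyloxy)phenyl]-5,7-dihydroxy-4H-chromen-4-one | O=c1c(-c2ccc(OCc3ccccc3)cc2OCc2ccccc2)coc2cc(O)cc(O)c12
F8 | step 1 | 2-(2,4-dimethoxyphenyl)-1-(2,4,6-trihydroxyphenyl)ethan-1-iminium chloride | COc1ccc(CC(=[NH2+])c2c(O)cc(O)cc2O)c(OC)c1.[Cl-]
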